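- Wednesday's: solid electrophile 0.75 M; nucleophile 0.55 M; free base 0.55 M (in portions, 3); run made earlier; portions every 3.0 min
- flask: solid electrophile 0.50 M; nucleophile 0.550 M; free base 0.550 M (in portions, 3); time 6.0 h; the portions of free base follow each other after 3.0 min, the first at the start

Wednesday's run (percent of the solid electrophile charged)

| time / min | electrophile / % | product / % |
|---|---|---|
| 6.00 | 1.5 | 1.1 |
| 10.0 | 2.4 | 1.0 |
| 15.0 | 2.7 | 2.2 |
| 25.0 | 3.0 | 3.9 |
| 40.0 | 3.7 | 7.1 |
| 80.0 | 4.5 | 15.2 |

(standard deviation of a reading: 0.3 percentage points)

- solid electrophile is a solid; its amount is given per volume of the solution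
- the analysis behind the earlier runs scatters by 0.3 percentage points, standard deviation
- at the start none of the solid electrophile is in solution
- electrophile means what is dissolved; the solid is not counted in it

* amount of electrophile in percent of the solid electrophile charged, at 80 min, 3.0 h and 6.0 h

1. The leftover of Wednesday's run was its solid: at 80.0 min electrophile and product together came to 0.148 M, less than the 0.75 M charged, so solid still lay in that flask.

2. The new flask looked nearly the same, with equal nucleophile, free base and portions but less solid. I assumed that dissolving goes by how far [electrophile] stands below its solubility, however much solid lies there, as long as some is left. On that assumption both flasks follow one molar course, and their percentages differ by the charge they are divided by.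

3. So I carried one quantity, the solid-blind level, Wednesday's [electrophile] in molar terms at 80.0 min: 0.0338 M. Against the new flask's charge it would be 6.75 %. Wednesday's dissolved amount would be 29.5 % of that charge, so the new flask keeps solid at that time too.

4. Wednesday's electrophile was still climbing, from 3.7 % to 4.5 %, which is 1.50 × 10⁻⁴ M min⁻¹. Two scattered readings carry that line, so it is rough. Drawn straight from the carried level, it gave me 9.75 % at 3.0 h and 15.1 % at 6.0 h.

5. The forecast gave 4.9 %, 4.8 % and 4.4 %, lower than my figure at each time, on the words “I assume kd scales with remaining solid; this is the main uncertainty.”

6. The new flask gave 6.64 %, 9.91 % and 13.7 %. The mechanism behind it: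

    electrophile + nucleophile → acid set free + product (k = 0.128 M⁻¹ min⁻¹)
    nucleophile + acid set free ⇌ protonated nucleophile, settled at all times (K = 820 M⁻¹)
    acid set free + free base ⇌ salt of the base (K = 3.20 M⁻¹, k = 0.662 M⁻¹ min⁻¹)
    solid electrophile ⇌ electrophile, rate k4*(cs4 - [electrophile]) while solid is left; crystals form when [electrophile] > cs4 (solubility = 0.0740 M, k = 0.0375 min⁻¹)

At 3.00 h the new flask held 0.213 M of protonated nucleophile beside 0.219 M of product, with 21.3 % of the nucleophile left. Its [electrophile] at 80 min was 0.0332 M, beside the carried 0.0338 M. At 6.0 h its [electrophile] was 0.0685 M, twice the carried level, against a solubility of 0.074 M.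

The earlier runs and the new flask are calculated with made-up constants, noise included.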